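Cedar's [G] stood at 21% from 4.00 min on, and its last [E] was 7%, in a flask charged with 1.5 equiv of D.

| flask | G | D | temperature | remark | time |
|---|---|---|---|---|---|
| birch | 0.34 M | 1.5 equiv | 65 °C | run made earlier |  |
| cedar | 0.75 M | 1.5 equiv | 100 °C | run made earlier |  |
| elm | 0.50 M | 2.2 equiv | 65 °C | run made earlier |  |
| north | 0.50 M | 1.50 equiv |  | at 70 °C until 1.5 min, from then on at 130 °C | 3.0 min |
| north-east | 0.50 M | 1.50 equiv | 130 °C |  | 3.0 min |
| south-east | 0.50 M | 1.50 equiv | 100 °C |  | 3.0 min |
| north-west | 0.50 M | 1.50 equiv | 70 °C |  | 3.0 min |

- birch (time / min: E / %, G / %): 4.00: 22, 63; 6.00: 13, 55; 12.0: 8, 44; 20.0: 7, 39; 25.0: 6, 32; 30.0: 7, 32; 50.0: 3, 27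
- cedar (time / min: E / %, G / %): 0.667: 18, 37; 0.833: 15, 32; 1.33: 8, 30; 2.00: 9, 24; 4.00: 6, 21; 6.00: 5, 21; 8.00: 7, 21
- elm (time / min: E / %, G / %): 4.00: 17, 37; 6.00: 11, 34; 12.0: 5, 24; 25.0: 5, 11; 50.0: 0, 7

(scatter of a reading: 2 percentage points)

- which flask leads in amount of E, in percent of the G charged ("all alike" within 1.5 percentage points) (north / north-east / south-east / north-west / all alike)
- how much E is there at the end, in percent of the G charged: north
- how much E is there at the end, in percent of the G charged: north-east
- how much E is there at the end, in percent of the G charged: south-east
- how much E is there at the end, in percent of the G charged: north-west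

- reactions considered so far: D + E -> X; G -> J; G + D -> E

Nobody measured D, so I read it from the other species. Each G that becomes E takes one D, and each E that goes on to X takes another. With J neglected, twice [G] plus [E] therefore falls by one point for each point of D spent. Cedar's last three readings average to 48.0%. I call this the stall sum: the value of twice [G] plus [E], in percent of the G charged, at which the D left counts as zero in a flask of this charge, D being the limiting reagent. In a flask of this charge, with J neglected, the excess of the sum over it, divided by the equivalents charged, is the part of its own D still in hand.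

Elm, with 2.2 equiv, has a different charge, so I set it aside. Birch at 6.00 min comes out at 50.0% of its D, with [E] at 13%. Cedar at 2.00 min comes out at 6.00%, with [E] at 9%. So in these two readings [E] stood higher where more D was left.

What mattered next was how far each new flask got in 3.0 min. North-west, at 70 °C, is warmer than birch and richer in G, so I placed it near birch's first two readings, with [E] between 13% and 22%. South-east has cedar's temperature but less G and a longer time, and I placed it, as an estimate, near cedar at 2.00 min. North and north-east end hotter, and I placed them no higher. I expected north-west to lead.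

The forecast gave 16% for north-west, 8% for south-east, 7% for north and 6% for north-east, holding that “E is a transient intermediate”.

North-west gave 18.9% of E, south-east 6.71%, north 3.76% and north-east 2.84%, so north-west led.

    D + E → X (k = 0.110 M⁻¹ s⁻¹, Ea = 59.0 kJ mol⁻¹)
    G → J (k = 2.02 × 10⁻⁵ s⁻¹, Ea = 127 kJ mol⁻¹)
    G + D → E, rate k3*[G]^2*[D] (k = 0.104 M⁻² s⁻¹, Ea = 52.0 kJ mol⁻¹)
    (constants at 100 °C)

From its [G] and [E], the stall sum put north-west's D at 45.3% of its charge, and the flask held 44.0%. North read at 80 s came to 66.6%, and that flask held 65.3%. E stayed low in north-east mainly because of the step D + E → X: with that step taken away, north-east held 90.8% of E instead of 2.84%.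

(All runs stem from a simulated flask with constants of no real substance, and the scatter is random.)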